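## Retrosynthetic overview

1. Both bought rings are kept intact: the chromone of noreugenin (1; protected as 2, iodinated to 3) and the butenolide of (S)-5-(hydroxymethyl)furan-2(5H)-one (4; tosylate 5), the only chiral input.
2. Key disconnection C8–C4′: 3 + 5 give trans-lactone 6 by light-driven aryl-radical conjugate addition, anti to the bought stereocentre.
3. Piperidine disconnection (N1′–C2′ and N1′–C6′): lactone 6 + MeNH2 give hydroxy-δ-lactam 7. The lactone oxygen becomes the C3′ oxygen, so trans on the lactone becomes cis on the piperidine.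
4. Ester disconnection: 7 + 3,4-dimethoxybenzoyl chloride (8) give 9; lactam C=O to CH2 gives 10; MOM removal gives chrotacumine D (11).
5. Ring order: chromone (bought), then γ-lactone (bought, arylated), then piperidinone, then piperidine.

Assumption: 1 and 4 are bought as catalogue compounds (4 is made industrially from levoglucosenone or L-glutamic acid).

## Route

Step 1
Reactants: 1, noreugenin (5,7-dihydroxy-2-methyl-4H-chromen-4-one)
Product: 2, 5,7-bis(methoxymethoxy)-2-methyl-4H-chromen-4-one
Conditions: NaH (2.3 equiv), MOMCl (2.5 equiv), DMF, 0 °C → rt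
Reagents that add atoms: chloromethyl methyl ether (MOMCl), COCCl
Why: Williamson-type O-alkylation of both phenoxides (NaH breaks the 5-OH···O=C chelate); MOM offers no aryl or allyl group for the later C8 radical to cyclise onto and is later removed by acid without touching the methyl ethers or the ester.

Step 2
Reactants: 2, 5,7-bis(methoxymethoxy)-2-methyl-4H-chromen-4-one
Product: 3, 8-iodo-5,7-bis(methoxymethoxy)-2-methyl-4H-chromen-4-one
Conditions: NIS (1.1 equiv), DMF, rt → 40 °C, dark
Reagents that add atoms: N-iodosuccinimide, O=C1CCC(=O)N1I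
Why: Electrophilic aromatic iodination; in 5,7-dialkoxychromones C8 (para to 5-OR, flanked by one OR and the ring oxygen) is expected to react before C6 (between two OR groups).

Step 3
Reactants: 4, (S)-5-(hydroxymethyl)furan-2(5H)-one
Product: 5, [(2S)-5-oxo-2,5-dihydrofuran-2-yl]methyl 4-methylbenzenesulfonate
Conditions: TsCl (1.2 equiv), pyridine, CH2Cl2, 0 °C
Reagents that add atoms: p-toluenesulfonyl chloride, Cc1ccc(S(=O)(=O)Cl)cc1
Why: O-sulfonylation of the primary alcohol; weak base at 0 °C avoids γ-deprotonation of the butenolide, so the bought stereocentre is untouched.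

Step 4
Reactants: 3, 8-iodo-5,7-bis(methoxymethoxy)-2-methyl-4H-chromen-4-one; 5, (S)-butenolide tosylate (4 equiv, excess recovered)
Product: 6, [(2S,3R)-3-[5,7-bis(methoxymethoxy)-2-methyl-4-oxo-4H-chromen-8-yl]-5-oxooxolan-2-yl]methyl 4-methylbenzenesulfonate (trans lactone)
Conditions: 10-phenylphenothiazine (5 mol %), Hantzsch ester (2 equiv, in portions), 2,6-lutidine (1.5 equiv), degassed MeCN (0.3 M in 3), 390 nm LEDs, 20 °C
Reagents that add atoms: none (the new H comes from the Hantzsch ester)
Why: Proposed new method: the excited photoreductant transfers an electron to the chromone π-system of 3 (a built-in electron antenna), iodide is lost to give the chromon-8-yl σ-radical, this adds to the butenolide β-carbon anti to the CH2OTs group (1,2-induction on the five-membered ring sets the new centre as 3R, trans), and the α-lactone radical takes H from the Hantzsch ester; the closest known reactions are photoredox Giese-type hydroarylation of Michael acceptors with (hetero)aryl halides and anti-selective alkyl-radical additions to 5-substituted 2(5H)-furanones, but an aryl radical adding to a γ-stereogenic butenolide under substrate control has not been shown.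

Step 5
Reactants: 6, trans lactone tosylate
Product: 7, (4R,5S)-4-[5,7-bis(methoxymethoxy)-2-methyl-4-oxo-4H-chromen-8-yl]-5-hydroxy-1-methylpiperidin-2-one (OH and aryl cis)
Conditions: MeNH2 (2 M in THF, 8 equiv), THF/EtOH, 0 °C → rt; concentrate; AcOH (0.3 equiv), toluene, 90 °C
Reagents that add atoms: methylamine, CN
Why: SN2 amination and lactone aminolysis followed by O→N acyl transfer (the known lactone-to-lactam ring switch of 5-(sulfonyloxymethyl)butyrolactones): whichever electrophile reacts first, heating funnels the material to the more stable δ-lactam, and no bond to either stereocentre is broken, so the trans lactone becomes the cis-(4R,5S) piperidinone.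

Step 6
Reactants: 7, cis hydroxy-lactam; 8, 3,4-dimethoxybenzoyl chloride (1.5 equiv)
Product: 9, (3S,4R)-4-[5,7-bis(methoxymethoxy)-2-methyl-4-oxo-4H-chromen-8-yl]-1-methyl-6-oxopiperidin-3-yl 3,4-dimethoxybenzoate
Conditions: Et3N, DMAP (0.5 equiv), CH2Cl2, 0 °C → rt
Reagents that add atoms: none other than reactant 8 (COc1ccc(C(Cl)=O)cc1OC)
Why: DMAP-catalysed acylation of the only free hydroxyl with retention at the C–O stereocentre; the tertiary lactam, MOM ethers and chromone do not react.

Step 7
Reactants: 9, ester lactam
Product: 10, (3S,4R)-4-[5,7-bis(methoxymethoxy)-2-methyl-4-oxo-4H-chromen-8-yl]-1-methylpiperidin-3-yl 3,4-dimethoxybenzoate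
Conditions: IrCl(CO)(PPh3)2 (1 mol %), (Me2HSi)2O (2.5 equiv), toluene, rt; then NaBH(OAc)3, AcOH, rt
Reagents that add atoms: none (only H is added; the lactam oxygen is lost)
Why: Chemoselective Ir-catalysed hydrosilylation of the tertiary lactam to the N,O-silyl acetal/enamine, then iminium reduction; the aryl ester, the chromone (a vinylogous ester) and the MOM ethers are far less reactive, and the enamine involves only C5–C6, so C4 is not epimerised.

Step 8
Reactants: 10, bis-MOM chrotacumine D
Product: 11, chrotacumine D, (3S,4R)-4-(5,7-dihydroxy-2-methyl-4-oxo-4H-chromen-8-yl)-1-methylpiperidin-3-yl 3,4-dimethoxybenzoate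
Conditions: HCl (3 M in MeOH), 0 °C → rt; NaHCO3 work-up
Reagents that add atoms: none
Why: Acid-catalysed acetal (MOM) cleavage, with methanol trapping the formaldehyde equivalent; the hindered benzoate ester, the aryl methyl ethers and both stereocentres are unaffected.

## Compound list

1 | noreugenin (5,7-dihydroxy-2-methyl-4H-chromen-4-one) | Cc1cc(=O)c2c(O)cc(O)cc2o1 | starting material
2 | 5,7-bis(methoxymethoxy)-2-methyl-4H-chromen-4-one | Cc1cc(=O)c2c(OCOC)cc(OCOC)cc2o1 | intermediate
3 | 8-iodo-5,7-bis(methoxymethoxy)-2-methyl-4H-chromen-4-one | Cc1cc(=O)c2c(OCOC)cc(OCOC)c(I)c2o1 | intermediate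
4 | (S)-5-(hydroxymethyl)furan-2(5H)-one | O=C1C=C[C@@H](CO)O1 | starting material
5 | [(2S)-5-oxo-2,5-dihydrofuran-2-yl]methyl 4-methylbenzenesulfonate | O=C1C=C[C@@H](COS(=O)(=O)c2ccc(C)cc2)O1 | intermediate
6 | [(2S,3R)-3-[5,7-bis(methoxymethoxy)-2-methyl-4-oxo-4H-chromen-8-yl]-5-oxooxolan-2-yl]methyl 4-methylbenzenesulfonate | O=C1C[C@H](c2c(OCOC)cc(OCOC)c3c(=O)cc(C)oc23)[C@@H](COS(=O)(=O)c4ccc(C)cc4)O1 | intermediate
7 | (4R,5S)-4-[5,7-bis(methoxymethoxy)-2-methyl-4-oxo-4H-chromen-8-yl]-5-hydroxy-1-methylpiperidin-2-one | O[C@@H]1CN(C)C(=O)C[C@@H]1c1c(OCOC)cc(OCOC)c2c(=O)cc(C)oc12 | intermediate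
8 | 3,4-dimethoxybenzoyl chloride | COc1ccc(C(Cl)=O)cc1OC | starting material
9 | (3S,4R)-4-[5,7-bis(methoxymethoxy)-2-methyl-4-oxo-4H-chromen-8-yl]-1-methyl-6-oxopiperidin-3-yl 3,4-dimethoxybenzoate | COc1ccc(C(=O)O[C@@H]2CN(C)C(=O)C[C@@H]2c2c(OCOC)cc(OCOC)c3c(=O)cc(C)oc23)cc1OC | intermediate
10 | (3S,4R)-4-[5,7-bis(methoxymethoxy)-2-methyl-4-oxo-4H-chromen-8-yl]-1-methylpiperidin-3-yl 3,4-dimethoxybenzoate | COc1ccc(C(=O)O[C@@H]2CN(C)CC[C@@H]2c2c(OCOC)cc(OCOC)c3c(=O)cc(C)oc23)cc1OC | intermediate
11 | chrotacumine D | COc1ccc(C(=O)O[C@@H]2CN(C)CC[C@@H]2c2c(O)cc(O)c3c(=O)cc(C)oc23)cc1OC | target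

## Summary

Total steps: 8. Longest linear sequence: 7 (steps 1, 2, 4, 5, 6, 7, 8).

Steps most likely to fail:

- **Step 4 (proposed new step).** Risks are reduction of the aryl radical to Ar–H before it adds, and a slow addition by the di-ortho-substituted radical. Fallback (known chemistry): Ni-catalysed electroreductive conjugate addition of iodide 3 to the O-TBS ether of 4 (NiBr2/bipyridine, DMF/pyridine, sacrificial Fe anode). This is an organonickel 1,4-addition, not a free-radical one, and is also anti to the γ-substituent. Desilylation and tosylation then rejoin the route at 6.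
- **Step 5.** Risks are competing tosylate displacement and lactone aminolysis, the epoxide pathway, and MeNH2 opening the chromone ring. Fallback: displace the tosylate of 6 with NaN3 while the lactone is intact, then Staudinger reduction so the primary amine triggers the O→N acyl shift to the NH-lactam. Acylate as in step 6, then N-methylate the lactam (NaH, MeI) before the reduction.
- **Step 7.** The risk is competing reduction of the chromone. Fallback: avoid the lactam altogether. Reduce lactone 6 to the lactol with DIBAL-H at −78 °C, then reductive amination with MeNH2/NaBH(OAc)3. The resulting secondary amine closes the ring on the tosylate to give the N-methylpiperidinol directly, which is then acylated and deprotected.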